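- 3 questions stand, and they ask about a time far past Saturday's last reading at 8.00 min.

| setting | Saturday's | birch | cedar |
|---|---|---|---|
| substrate | 40 mM | 40 mM | 40 mM |
| coupling partner | 100 mM | 100 mM | 100 mM |
| free catalyst | 12 mM | 6.0 mM | 6.0 mM |
| temperature | 135 °C | 135 °C | 110 °C |
| remark | run made earlier |  |  |
| time |  | 80 min | 80 min |

Saturday's run (percent of the substrate charged)

| time / min | target / % |
|---|---|
| 0.667 | 12.2 |
| 1.00 | 19.4 |
| 2.00 | 32.3 |
| 3.00 | 39.3 |
| 5.00 | 42.9 |
| 8.00 | 34.3 |

(standard deviation of a reading: 0.5 percentage points)

- the numbers in the tables scatter by 0.5 percentage points (one standard deviation)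
- the earlier runs do not show what temperature does; that part of a forecast is a guess
- no earlier run changes the charge of free catalyst; that part of a forecast is a guess

* the best flask by amount of target, in percent of the substrate charged; "all alike" if 1.5 percentage points covers them all (birch / cedar / all alike)
* amount of target at the end, in percent of the substrate charged, birch
* amount of target at the end, in percent of the substrate charged, cedar

- Saturday's target peaks and then falls, so I read a rate from its last two readings: 0.0746 min⁻¹. This fall rate, the logarithmic drop of target per minute past its peak, means a half-life of 9.29 min, with the scatter of those readings in it.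
- My reckoning treats each flask as Saturday's curve on a slower clock: flask minutes divided by a slowdown give Saturday minutes, and beyond 8.00 min the curve continues from 34.3 % at the fall rate. For cooling I borrow the forecast's guessed factor of 5.
- My upper bound assumes that the lower catalyst charge also slows the whole curve, by a factor of 2.00. That gives 3.15 % in birch and 34.3 % in cedar.
- My lower bound assumes that catalyst does not slow the fall at all, which gives 0.160 % in birch and 18.9 % in cedar. Saturday's run does not change the catalyst charge, so it does not choose between the two bounds, but cedar's lower bound stands above birch's upper bound, so I pick cedar.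
- The forecast says cedar, with 3 % in birch, just under my upper bound, and 35 % in cedar, just over it: “This is a guess, but the peak is broad.”
- The flasks give cedar, with 0.123 % in birch and 16.8 % in cedar, each below my lower bound.

    catalyst intermediate C → released group + catalyst intermediate D (k = 1.70 min⁻¹, Ea = 102 kJ mol⁻¹)
    catalyst intermediate D → free catalyst + target (k = 170 min⁻¹, Ea = 98.0 kJ mol⁻¹)
    coupling partner + target → over-reaction product (k = 0.760 M⁻¹ min⁻¹, Ea = 85.0 kJ mol⁻¹)
    coupling partner + catalyst intermediate A ⇌ catalyst intermediate B (K = 36.0 M⁻¹, k = 4.20 M⁻¹ min⁻¹, Ea = 56.0 kJ mol⁻¹, ΔH = −7.00 kJ mol⁻¹)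
    catalyst intermediate B ⇌ catalyst intermediate C (K = 11.0, k = 2.70 min⁻¹, Ea = 111 kJ mol⁻¹, ΔH = −38.0 kJ mol⁻¹)
    substrate + free catalyst ⇌ catalyst intermediate A (K = 1300 M⁻¹, k = 490 M⁻¹ min⁻¹, Ea = 52.0 kJ mol⁻¹, ΔH = −82.0 kJ mol⁻¹)
    (constants at 110 °C)

- In birch, the step from catalyst intermediate B to catalyst intermediate C has half its turnover done by 4.37 min and 99.9 % done by 40.0 min. The step of coupling partner with target to over-reaction product runs on, pseudo-first-order with coupling partner at 21.2 % to 20.0 % of its charge, and target goes from 2.80 % at 40.0 min to 0.123 % at 80.0 min: a fall rate of 0.0782 min⁻¹ at half Saturday's catalyst, beside the carried 0.0746 min⁻¹.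
- For birch read at 20 min, the clock without catalyst slowing gives 14.0 %, and the computed flask holds 13.9 %.

(The data stem from a simulated flask with constants of no real substance.)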